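**Plan**
Retrosynthesis cuts the O8 and O9 ester bonds, then C9–C10, then C6–C7 with the lactone C12–O6 bond, then the enol ether (back to a C14 lactol), the C6=C14 bond of a cyclopentene, and C4–C15.
The feature used is the bridged enol ether O4–C14=C10 (2-oxabicyclo[3.2.1]octene): its β-carbon C10 is nucleophilic and lies next to the carbinol C9, so C9–C10 can form by attack of C10 on a C9 aldehyde, closing the seven-membered ring C1–C5–C6–C7–C8–C9–C10.
Forward, the cyclopentane comes first as one ring of a cis-bicyclo[3.3.0]octene; its second ring is cleaved and re-closed through oxygen to the bridged enol ether; the methylene γ-lactone is added together with C7–C9; the seven-membered ring closes last.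
Absolute configuration comes from an enantioselective epoxidation (future C4), from (S)-but-3-ene-1,2-diol (C8) and from (R)-2-methylbutanoic acid.
C1/C5 follow from the cis ring fusion, C4 from exo addition to the bicyclic ketone, C6/C7 from a chair allylzinc transition state anti to O8, and C9 from a non-chelated, dipole-opposed ring closure.

Key step: step 19

Numbering: guaianolide locants (C1–C15; O4 is the ether oxygen on C4) are used for all intermediates.
Assumption: the manganese–salen epoxidation is taken to attack the diene with the facial sense known for indene, the second double bond standing in for the arene, so that the (R,R) complex gives (1R,8S)-2; if the sense proves opposite, the (S,S) complex is used.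

Step 1
Reactants: 1 (1Z,3Z)-cycloocta-1,3-diene
Product: 2 (1R,8S)-9-oxabicyclo[6.1.0]non-2-ene
Conditions: (R,R)-N,N′-bis(3,5-di-tert-butylsalicylidene)cyclohexane-1,2-diaminomanganese chloride (trivalent manganese, cat.), NaOCl (aq., pH 11), 4-phenylpyridine N-oxide, CH2Cl2, 0 °C
Reagents that add atoms: sodium hypochlorite, [Na+].[O-]Cl
Why: Jacobsen–Katsuki epoxidation of a cis-disubstituted conjugated alkene; one double bond is oxidized on one enantiotopic face (the vinyl epoxide formed is deactivated toward a second oxidation), which sets the configuration of the future C4 and C5.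

Step 2
Reactants: 2 (1R,8S)-9-oxabicyclo[6.1.0]non-2-ene
Product: 3 (1S,2S,5S)-cis-bicyclo[3.3.0]oct-7-en-2-ol (endo hydroxyl)
Conditions: LiNEt2, Et2O, reflux; aq. NH4Cl
Reagents that add atoms: none
Why: Base-induced transannular rearrangement of a medium-ring epoxide, known for this epoxide: lithiation at the allylic epoxide carbon gives a carbenoid that inserts into the C–H bond across the ring, so the cis ring fusion (future C1 and C5) and the endo hydroxyl follow from the epoxide, while the oxygen-bearing carbon (future C4) is not touched.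

Step 3
Reactants: 3 (1S,2S,5S)-cis-bicyclo[3.3.0]oct-7-en-2-ol
Product: 4 (1S,5S)-cis-bicyclo[3.3.0]oct-7-en-2-one
Conditions: Dess–Martin periodinane, NaHCO3, CH2Cl2, 0 °C
Reagents that add atoms: none
Why: Dess–Martin oxidation in a buffered, non-basic medium should keep the β,γ-double bond out of conjugation and leave the α-stereocentre C5 intact.

Step 4
Reactants: 4 (1S,5S)-cis-bicyclo[3.3.0]oct-7-en-2-one
Product: 5 (1S,2S,5S)-2-{[dimethyl(propan-2-yloxy)silyl]methyl}-cis-bicyclo[3.3.0]oct-7-en-2-ol
Conditions: iPrOMe2SiCH2MgCl, CeCl3, THF, −78 → 0 °C; aq. NH4Cl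
Reagents that add atoms: [(isopropoxydimethylsilyl)methyl]magnesium chloride, CC(C)O[Si](C)(C)C[Mg]Cl
Why: 1,2-Addition of the Tamao hydroxymethyl-anion equivalent as its organocerium reagent suppresses enolization of the β,γ-unsaturated ketone; attack on the convex (exo) face puts the new hydroxyl endo, that is O4 cis to C5–C6 and C1–C10, and sets C4.

Step 5
Reactants: 5 (1S,2S,5S)-2-{[dimethyl(propan-2-yloxy)silyl]methyl}-cis-bicyclo[3.3.0]oct-7-en-2-ol
Product: 6 (1S,2S,5S)-2-(hydroxymethyl)-cis-bicyclo[3.3.0]oct-7-en-2-ol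
Conditions: H2O2 (30 %), KHCO3, THF/MeOH, 50 °C
Reagents that add atoms: hydrogen peroxide, OO
Why: Tamao–Fleming oxidation replaces the C15–Si bond by C15–O; the isolated ring alkene is inert to basic hydrogen peroxide.

Step 6
Reactants: 6 (1S,2S,5S)-2-(hydroxymethyl)-cis-bicyclo[3.3.0]oct-7-en-2-ol
Product: 7 (1S,2S,5S)-2-{[(tert-butyldimethylsilyl)oxy]methyl}-cis-bicyclo[3.3.0]oct-7-en-2-ol
Conditions: TBSCl, imidazole, CH2Cl2, 0 °C
Reagents that add atoms: tert-butyldimethylsilyl chloride, CC(C)(C)[Si](C)(C)Cl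
Why: Silylation should take only the primary hydroxyl, the tertiary endo hydroxyl being too hindered.

Step 7
Reactants: 7 (1S,2S,5S)-2-{[(tert-butyldimethylsilyl)oxy]methyl}-cis-bicyclo[3.3.0]oct-7-en-2-ol
Product: 9 (1S,5S,8R)-1-{[(tert-butyldimethylsilyl)oxy]methyl}-3-hydroxy-2-oxabicyclo[3.2.1]octane-8-carbaldehyde (C14 lactol), via ozonide 8 (not isolated)
Conditions: O3, CH2Cl2, −78 °C; then PPh3, −78 °C → rt
Reagents that add atoms: ozone, [O-][O+]=O
Why: Ozonolysis with reductive work-up cleaves the cyclopentene C6=C14; the C14 aldehyde is captured by the cis tertiary hydroxyl as a six-membered bridged lactol, whereas C6 could only form a four-membered ring and stays a free aldehyde, so the two termini are told apart.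

Step 8
Reactants: 9 lactol aldehyde
Product: 10 (1S,5S,8R)-1-{[(tert-butyldimethylsilyl)oxy]methyl}-3-hydroxy-2-oxabicyclo[3.2.1]octane-8-carboxylic acid
Conditions: NaClO2, NaH2PO4, 2-methyl-2-butene, t-BuOH/H2O, 0 °C → rt
Reagents that add atoms: sodium chlorite, [Na+].[O-]Cl=O
Why: Pinnick oxidation takes the free aldehyde to the acid and leaves the closed hemiacetal; the weakly acidic buffer avoids epimerization or β-elimination at C5.

Step 9
Reactants: 10 lactol acid
Product: 11 methyl (1S,5S,8R)-1-{[(tert-butyldimethylsilyl)oxy]methyl}-3-hydroxy-2-oxabicyclo[3.2.1]octane-8-carboxylate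
Conditions: TMSCHN2, toluene/MeOH, 0 °C
Reagents that add atoms: (trimethylsilyl)diazomethane, C[Si](C)(C)C=[N+]=[N-]
Why: Esterification with (trimethylsilyl)diazomethane in methanol is selective for the carboxylic acid and does not touch the lactol.

Step 10
Reactants: 11 lactol methyl ester
Product: 13 methyl (1S,5S,8R)-1-{[(tert-butyldimethylsilyl)oxy]methyl}-2-oxabicyclo[3.2.1]oct-3-ene-8-carboxylate, via anomeric mesylate 12 (not isolated)
Conditions: MsCl, Et3N, CH2Cl2, 0 °C → reflux
Reagents that add atoms: none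
Why: Standard lactol-to-glycal dehydration: the anomeric hydroxyl is mesylated (12) and triethylamine removes a C10 proton in an E1-like elimination through the oxocarbenium ion, C10 carrying the only β-hydrogens.

Step 11
Reactants: 13 enol ether methyl ester
Product: 14 [(1S,5S,8S)-1-{[(tert-butyldimethylsilyl)oxy]methyl}-2-oxabicyclo[3.2.1]oct-3-en-8-yl]methanol
Conditions: iBu2AlH, CH2Cl2, −78 → 0 °C; aq. potassium sodium tartrate
Reagents that add atoms: none
Why: Hydride reduction of the methyl ester to the primary alcohol; enol ether and silyl ether are inert to iBu2AlH.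

Step 12
Reactants: 14 primary alcohol
Product: 15 (1S,5S,8R)-1-{[(tert-butyldimethylsilyl)oxy]methyl}-2-oxabicyclo[3.2.1]oct-3-ene-8-carbaldehyde
Conditions: Dess–Martin periodinane, NaHCO3, CH2Cl2, 0 °C; used crude
Reagents that add atoms: none
Why: Buffered Dess–Martin oxidation gives the β-alkoxy aldehyde under conditions that neither hydrolyse the enol ether nor epimerize C5.

Step 13
Reactants: 16 (S)-but-3-ene-1,2-diol
Product: 17 (4S)-4-ethenyl-2-(4-methoxyphenyl)-1,3-dioxolane (both acetal epimers)
Conditions: 4-MeOC6H4CH(OMe)2, PPTS (cat.), CH2Cl2, rt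
Reagents that add atoms: 4-methoxybenzaldehyde dimethyl acetal, COc1ccc(C(OC)OC)cc1
Why: Acid-catalysed transacetalization gives the 4-methoxybenzylidene acetal of the 1,2-diol; the stereocentre (future C8) is not involved.

Step 14
Reactants: 17 4-methoxybenzylidene acetal
Product: 18 (S)-2-[(4-methoxybenzyl)oxy]but-3-en-1-ol
Conditions: iBu2AlH, CH2Cl2, −78 → 0 °C; aq. potassium sodium tartrate
Reagents that add atoms: none
Why: Reductive acetal opening: aluminium binds the less hindered primary oxygen, that C–O bond breaks and hydride is delivered to the oxocarbenium ion, so the 4-methoxybenzyl group stays on the secondary oxygen.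

Step 15
Reactants: 18 (S)-2-[(4-methoxybenzyl)oxy]but-3-en-1-ol, 19 2-(bromomethyl)prop-2-enoic acid
Product: 20 (S)-2-[(4-methoxybenzyl)oxy]but-3-en-1-yl 2-(bromomethyl)prop-2-enoate
Conditions: DCC, DMAP (cat.), CH2Cl2, 0 °C
Reagents that add atoms: none
Why: Steglich esterification of the primary alcohol; low temperature and catalytic DMAP limit attack on the allylic bromide.

Step 16
Reactants: 20 diene ester
Product: 21 (S)-3-(bromomethyl)-5-[(4-methoxybenzyl)oxy]-5,6-dihydro-2H-pyran-2-one
Conditions: RuCl2(H2IMes)(=CH-C6H4-2-OiPr) (second-generation Hoveyda–Grubbs catalyst, H2IMes = 1,3-dimesitylimidazolidin-2-ylidene, cat.), CH2Cl2 (dilute), 40 °C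
Reagents that add atoms: none
Why: Ring-closing metathesis of an acrylate-type ester with a terminal alkene gives the α-substituted α,β-unsaturated δ-lactone; the phosphine-free catalyst cannot be alkylated by the allylic bromide, and the ring fixes C8 cis to the carbonyl carbon across C7=C11.

Step 17
Reactants: 15 bicyclic enol ether aldehyde, 21 bromomethyl lactone
Product: 24 (1S,4S,5S,6S,7S,8S)-hydroxy γ-lactone (α-methylene-γ-butyrolactone bearing the bicycle at C6 and the CH(OPMB)CH2OH chain at C7; H6 and H7 trans), via allylzinc bromide 22 (not isolated), via δ-lactone carbinol 23 (not isolated)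
Conditions: Zn dust (activated with TMSCl), THF, 0 → 45 °C; aq. NaHCO3
Reagents that add atoms: none
Why: Barbier-type (Dreiding–Schmidt) α-methylene lactone synthesis: the allylzinc adds through its γ-carbon C7 in a closed Zimmerman–Traxler chair; because the lactone ring holds C8 trans to the CH2Zn terminus the adduct is anti (C6/C7, later the trans lactone), C7 bonds on the ring face anti to the OPMB group, the aldehyde is attacked on the face turned away from C1–C10 (zinc bridging O6 and the ring oxygen O4, attack past H5), and the zinc alkoxide then shifts the acyl group from O9 to O6, which forms the γ-lactone and frees the C9 hydroxyl.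

Step 18
Reactants: 24 hydroxy γ-lactone
Product: 25 (1S,4S,5S,6S,7S,8S)-C9 aldehyde (substrate of the ring closure)
Conditions: Dess–Martin periodinane, NaHCO3, CH2Cl2, 0 °C; used crude
Reagents that add atoms: none
Why: Buffered Dess–Martin oxidation of the primary alcohol gives the α-alkoxy aldehyde without acid or base, so the enol ether and the C8 stereocentre are preserved.

Step 19
Reactants: 25 C9 aldehyde
Product: 26 (1R,4S,5S,6S,7S,8S,9S)-9-hydroxy-8-[(4-methoxybenzyl)oxy]-15-[(tert-butyldimethylsilyl)oxy]-4,14-epoxyguaia-10(14),11(13)-dien-12,6-olide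
Conditions: Me2AlCl (1.2 equiv), CH2Cl2, −78 → −40 °C; aq. potassium sodium tartrate/NaHCO3
Reagents that add atoms: none
Why: Proposed new method: Me2AlCl binds the C9 aldehyde oxygen, the enol ether attacks through its β-carbon C10 to give an oxocarbenium ion at C14, and the aluminate removes the C10 proton as methane, so the enol ether C10=C14 is restored and a neutral aluminium alkoxide rather than a protic acid is left; the closest known reactions are Me2AlCl-promoted Prins and carbonyl-ene cyclizations of aldehydes and the electrophilic substitution of glycals at their nucleophilic carbon (Vilsmeier formylation). The seven-membered ring C1–C5–C6–C7–C8–C9–C10 closes in a 7-(enol-exo)-exo-trig mode: C10 becomes a ring member, while C14 and the carbonyl oxygen stay outside. The new stereocentre C9 is set by a non-chelated, dipole-opposed (Cornforth) arrangement of C9=O and C8–OPMB, in which C10, held by the tether on the C7 side of the aldehyde, can reach only the face that gives O9 trans to O8 (9α-OH, 9S). The step needs this facial selectivity and clean proton loss in preference to ionization of the new allylic C9–O bond; a monodentate Lewis acid in near-equimolar amount is chosen because a chelate between O8 and O9 would hold the two oxygens syn and lead to the 8,9-cis isomer, and the methane-releasing reagent keeps the medium free of acid. The rigid bicycle and the trans-fused lactone hold C10 within bonding distance of C9, and since the nucleophile is regenerated the product already carries the enol ether of the target.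

Step 20
Reactants: 26 tetracyclic C9 alcohol
Product: 27 (1R,4S,5S,6S,7S,8S,9S)-9-acetoxy-8-[(4-methoxybenzyl)oxy]-15-[(tert-butyldimethylsilyl)oxy]-4,14-epoxyguaia-10(14),11(13)-dien-12,6-olide
Conditions: Ac2O, pyridine, DMAP (cat.), CH2Cl2, 0 °C
Reagents that add atoms: acetic anhydride, CC(=O)OC(C)=O
Why: Acylation of the secondary allylic alcohol under basic conditions, which do not ionize the allylic C9–O bond.

Step 21
Reactants: 27 C9 acetate
Product: 28 (1R,4S,5S,6S,7R,8S,9S)-9-acetoxy-8-hydroxy-15-[(tert-butyldimethylsilyl)oxy]-4,14-epoxyguaia-10(14),11(13)-dien-12,6-olide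
Conditions: DDQ, CH2Cl2/pH 7 phosphate buffer, 0 °C
Reagents that add atoms: none
Why: Oxidative cleavage of the 4-methoxybenzyl ether; the buffered neutral medium should spare the enol ether, the allylic acetate and the silyl ether.

Step 22
Reactants: 28 C8 alcohol, 29 (R)-2-methylbutanoic acid
Product: 30 (1R,4S,5S,6S,7S,8S,9S)-9-acetoxy-8-{[(2R)-2-methylbutanoyl]oxy}-15-[(tert-butyldimethylsilyl)oxy]-4,14-epoxyguaia-10(14),11(13)-dien-12,6-olide
Conditions: DCC, DMAP, CH2Cl2, 0 °C → rt
Reagents that add atoms: none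
Why: Steglich esterification of the secondary alcohol; at low temperature the α-stereocentre of the saturated acid should not epimerize, and acylation should outrun migration of the neighbouring acetate.

Step 23
Reactants: 30 silyl-protected target
Product: 31 CNP0013863.3
Conditions: HF·pyridine, pyridine, THF, 0 °C → rt
Reagents that add atoms: none
Why: Fluoride cleavage of the primary silyl ether; buffering with pyridine should leave the enol ether, the allylic acetate, both esters and the methylene lactone intact.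

**Compound list**
1 | (1Z,3Z)-cycloocta-1,3-diene | C1=CC=CCCCC1 | starting material
2 | (1R,8S)-9-oxabicyclo[6.1.0]non-2-ene | C1=C[C@H]2O[C@H]2CCCC1 | intermediate
3 | (1S,2S,5S)-cis-bicyclo[3.3.0]oct-7-en-2-ol (endo hydroxyl) | O[C@H]1CC[C@H]2CC=C[C@@H]12 | intermediate
4 | (1S,5S)-cis-bicyclo[3.3.0]oct-7-en-2-one | O=C1CC[C@H]2CC=C[C@@H]12 | intermediate
5 | (1S,2S,5S)-2-{[dimethyl(propan-2-yloxy)silyl]methyl}-cis-bicyclo[3.3.0]oct-7-en-2-ol (hydroxyl endo) | O[C@@]1(C[Si](C)(C)OC(C)C)CC[C@H]2CC=C[C@@H]12 | intermediate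
6 | (1S,2S,5S)-2-(hydroxymethyl)-cis-bicyclo[3.3.0]oct-7-en-2-ol | O[C@@]1(CO)CC[C@H]2CC=C[C@@H]12 | intermediate
7 | (1S,2S,5S)-2-{[(tert-butyldimethylsilyl)oxy]methyl}-cis-bicyclo[3.3.0]oct-7-en-2-ol | O[C@@]1(CO[Si](C)(C)C(C)(C)C)CC[C@H]2CC=C[C@@H]12 | intermediate
8 | ozonide of 7 (1,2,4-trioxolane across C6 and C14) | O[C@@]1(CO[Si](C)(C)C(C)(C)C)CC[C@H]2CC3OOC(O3)[C@@H]12 | intermediate
9 | (1S,5S,8R)-1-{[(tert-butyldimethylsilyl)oxy]methyl}-3-hydroxy-2-oxabicyclo[3.2.1]octane-8-carbaldehyde (C14 lactol, both lactol epimers; formyl group on the one-carbon bridge syn to the oxygen bridge) | O=C[C@@H]1[C@@H]2CC(O)O[C@@]1(CO[Si](C)(C)C(C)(C)C)CC2 | intermediate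
10 | (1S,5S,8R)-1-{[(tert-butyldimethylsilyl)oxy]methyl}-3-hydroxy-2-oxabicyclo[3.2.1]octane-8-carboxylic acid | OC(=O)[C@@H]1[C@@H]2CC(O)O[C@@]1(CO[Si](C)(C)C(C)(C)C)CC2 | intermediate
11 | methyl (1S,5S,8R)-1-{[(tert-butyldimethylsilyl)oxy]methyl}-3-hydroxy-2-oxabicyclo[3.2.1]octane-8-carboxylate | COC(=O)[C@@H]1[C@@H]2CC(O)O[C@@]1(CO[Si](C)(C)C(C)(C)C)CC2 | intermediate
12 | anomeric mesylate of 11 | COC(=O)[C@@H]1[C@@H]2CC(OS(C)(=O)=O)O[C@@]1(CO[Si](C)(C)C(C)(C)C)CC2 | intermediate
13 | methyl (1S,5S,8R)-1-{[(tert-butyldimethylsilyl)oxy]methyl}-2-oxabicyclo[3.2.1]oct-3-ene-8-carboxylate | COC(=O)[C@@H]1[C@@H]2C=CO[C@@]1(CO[Si](C)(C)C(C)(C)C)CC2 | intermediate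
14 | [(1S,5S,8S)-1-{[(tert-butyldimethylsilyl)oxy]methyl}-2-oxabicyclo[3.2.1]oct-3-en-8-yl]methanol | OC[C@@H]1[C@@H]2C=CO[C@@]1(CO[Si](C)(C)C(C)(C)C)CC2 | intermediate
15 | (1S,5S,8R)-1-{[(tert-butyldimethylsilyl)oxy]methyl}-2-oxabicyclo[3.2.1]oct-3-ene-8-carbaldehyde (formyl group syn to the enol ether bridge) | O=C[C@@H]1[C@@H]2C=CO[C@@]1(CO[Si](C)(C)C(C)(C)C)CC2 | intermediate
16 | (S)-but-3-ene-1,2-diol | OC[C@@H](O)C=C | starting material
17 | (4S)-4-ethenyl-2-(4-methoxyphenyl)-1,3-dioxolane (both acetal epimers) | C=C[C@H]1COC(O1)c2ccc(OC)cc2 | intermediate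
18 | (S)-2-[(4-methoxybenzyl)oxy]but-3-en-1-ol | OC[C@@H](OCc1ccc(OC)cc1)C=C | intermediate
19 | 2-(bromomethyl)prop-2-enoic acid | C=C(CBr)C(=O)O | starting material
20 | (S)-2-[(4-methoxybenzyl)oxy]but-3-en-1-yl 2-(bromomethyl)prop-2-enoate | C=C(CBr)C(=O)OC[C@@H](OCc1ccc(OC)cc1)C=C | intermediate
21 | (S)-3-(bromomethyl)-5-[(4-methoxybenzyl)oxy]-5,6-dihydro-2H-pyran-2-one | O=C1OC[C@@H](OCc2ccc(OC)cc2)C=C1CBr | intermediate
22 | allylzinc bromide from 21 | O=C1OC[C@@H](OCc2ccc(OC)cc2)C=C1C[Zn]Br | intermediate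
23 | δ-lactone carbinol: 3-methylene-5-[(4-methoxybenzyl)oxy]tetrahydropyran-2-one bearing at C7 the CH(OH) group (C6) attached to the bicycle of 15; C6–OH and C8 anti, C6 and OPMB trans on the δ-lactone | C=C1C(=O)OC[C@@H](OCc2ccc(OC)cc2)[C@@H]1[C@H](O)[C@@H]3[C@@H]4C=CO[C@@]3(CO[Si](C)(C)C(C)(C)C)CC4 | intermediate
24 | (1S,4S,5S,6S,7S,8S)-hydroxy γ-lactone: 3-methylene-γ-butyrolactone with the bicycle of 15 at C6 and the (S)-CH(OPMB)CH2OH chain at C7, H6 and H7 trans | C=C1C(=O)O[C@@H]([C@H]1[C@H](OCc2ccc(OC)cc2)CO)[C@@H]3[C@@H]4C=CO[C@@]3(CO[Si](C)(C)C(C)(C)C)CC4 | intermediate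
25 | (1S,4S,5S,6S,7S,8S)-C9 aldehyde of 24 | C=C1C(=O)O[C@@H]([C@H]1[C@H](OCc2ccc(OC)cc2)C=O)[C@@H]3[C@@H]4C=CO[C@@]3(CO[Si](C)(C)C(C)(C)C)CC4 | intermediate
26 | (1R,4S,5S,6S,7S,8S,9S)-9-hydroxy-8-[(4-methoxybenzyl)oxy]-15-[(tert-butyldimethylsilyl)oxy]-4,14-epoxyguaia-10(14),11(13)-dien-12,6-olide (1αH,5αH,6βH,7αH; 8β-O, 9α-OH) | C=C1C(=O)O[C@H]2[C@H]1[C@H](OCc4ccc(OC)cc4)[C@@H](O)C1=CO[C@@]3(CO[Si](C)(C)C(C)(C)C)CC[C@@H]1[C@@H]23 | intermediate
27 | 9-O-acetate of 26 | C=C1C(=O)O[C@H]2[C@H]1[C@H](OCc4ccc(OC)cc4)[C@@H](OC(C)=O)C1=CO[C@@]3(CO[Si](C)(C)C(C)(C)C)CC[C@@H]1[C@@H]23 | intermediate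
28 | (1R,4S,5S,6S,7R,8S,9S)-9-acetoxy-8-hydroxy-15-[(tert-butyldimethylsilyl)oxy]-4,14-epoxyguaia-10(14),11(13)-dien-12,6-olide | C=C1C(=O)O[C@H]2[C@H]1[C@H](O)[C@@H](OC(C)=O)C1=CO[C@@]3(CO[Si](C)(C)C(C)(C)C)CC[C@@H]1[C@@H]23 | intermediate
29 | (R)-2-methylbutanoic acid | CC[C@@H](C)C(O)=O | starting material
30 | 15-O-tert-butyldimethylsilyl ether of the target | C=C1C(=O)O[C@H]2[C@H]1[C@H](OC(=O)[C@H](C)CC)[C@@H](OC(C)=O)C1=CO[C@@]3(CO[Si](C)(C)C(C)(C)C)CC[C@@H]1[C@@H]23 | intermediate
31 | CNP0013863.3, (1R,4S,5S,6S,7S,8S,9S)-9-acetoxy-15-hydroxy-8-{[(2R)-2-methylbutanoyl]oxy}-4,14-epoxyguaia-10(14),11(13)-dien-12,6-olide | C=C1C(=O)O[C@H]2[C@H]1[C@H](OC(=O)[C@H](C)CC)[C@@H](OC(C)=O)C1=CO[C@@]3(CO)CC[C@@H]1[C@@H]23 | target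

**Step count**
Total: 23 steps. Longest linear sequence: 19 steps (steps 1–12 and 17–23); steps 13–16 make the lactone fragment 21.

**Steps most likely to fail**

Step 19 (ring closure). The aluminium-bound product may ionize at the new allylic C9–O bond (Ferrier-type loss of the hydroxyl), the enol ether may add to the methylene lactone instead of the aldehyde, or the aldehyde may be attacked with poor facial selectivity. The fallback sets out from 24 and comes back at 26. Iodination of the enol ether at C10 (NIS, AgNO3 cat., MeCN; the known one-step conversion of glycals into 2-iodoglycals) would give the vinyl iodide F1. Dess–Martin oxidation would give the iodo aldehyde F2. An intramolecular Nozaki–Hiyama–Kishi reaction (CrCl2, NiCl2 cat., DMSO) would then join C10 to C9 under neutral conditions and give 26.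

Step 17 (allylzinc addition). The aldehyde faces may be poorly differentiated, an open transition state may give the syn adduct, or the acyl shift from the δ- to the γ-lactone may stay incomplete. The fallback sets out from 21 (with 15) and comes back at 24. Miyaura-type allylic borylation of 21 (B2pin2, Pd2(dba)3 cat., DMSO) would give the allylboronate F3. Its thermal addition to 15 (toluene, 60 °C) can only pass through the closed six-membered boron–oxygen chair and would give the δ-lactone carbinol 23. This is isolated after aqueous work-up and isomerized to 24 with catalytic DBU in CH2Cl2.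

Step 10 (lactol dehydration). The elimination may stop at the anomeric chloride, or the bridged oxocarbenium ion may lose the tertiary C4–O bond (ring opening) instead of a C10 proton. The fallback sets out from 11 and comes back at 13. The lactol would be converted into the phenyl thioacetal F4 (PhSSPh, Bu3P, THF) and oxidized to the sulfoxide F5 (mCPBA, CH2Cl2, −78 °C). Heating (toluene, 110 °C, Et3N) would then give 13 by thermal syn elimination of benzenesulfenic acid, with no cationic intermediate.

**Further compounds**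
F1 | step 19 | C10 iodide of 24 (vinyl iodide on the enol ether) | C=C1C(=O)O[C@@H]([C@H]1[C@H](OCc2ccc(OC)cc2)CO)[C@@H]3[C@@H]4C(I)=CO[C@@]3(CO[Si](C)(C)C(C)(C)C)CC4
F2 | step 19 | C10 iodide of aldehyde 25 | C=C1C(=O)O[C@@H]([C@H]1[C@H](OCc2ccc(OC)cc2)C=O)[C@@H]3[C@@H]4C(I)=CO[C@@]3(CO[Si](C)(C)C(C)(C)C)CC4
F3 | step 17 | (S)-5-[(4-methoxybenzyl)oxy]-3-[(4,4,5,5-tetramethyl-1,3,2-dioxaborolan-2-yl)methyl]-5,6-dihydro-2H-pyran-2-one | O=C1OC[C@@H](OCc2ccc(OC)cc2)C=C1CB3OC(C)(C)C(C)(C)O3
F4 | step 10 | phenyl thioacetal of 11 (SPh in place of the lactol OH) | COC(=O)[C@@H]1[C@@H]2CC(Sc3ccccc3)O[C@@]1(CO[Si](C)(C)C(C)(C)C)CC2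
F5 | step 10 | sulfoxide of F4 | COC(=O)[C@@H]1[C@@H]2CC(S(=O)c3ccccc3)O[C@@]1(CO[Si](C)(C)C(C)(C)C)CC2
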